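The easy step is to follow s, the fraction of substrate left, and not the target: in beta, epsilon and eta the two sum to about the charge.

| flask | substrate | reagent | initiator | remark | time |
|---|---|---|---|---|---|
| beta | 1.4 M | 2.8 M (fed, over 3.0 d) | 19 mM | run made earlier; the fed solution adds 0.10 times the starting volume |  |
| epsilon | 1.4 M | 2.8 M (fed, over 3.0 d) | 42 mM | run made earlier; the fed solution adds 0.10 times the starting volume |  |
| eta | 0.70 M | 2.8 M (fed, over 3.0 d) | 28 mM | run made earlier; the fed solution adds 0.10 times the starting volume |  |
| flask | 1.4 M | 2.80 M (fed, over 3.0 d) | 28 mM | the fed solution adds 0.10 times the starting volume | 3.0 d |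

| run | time / d | target / % | substrate / % |
|---|---|---|---|
| beta | 0.167 | 10.3 | 89.3 |
| beta | 0.500 | 32.5 | 67.0 |
| beta | 0.833 | 49.7 | 50.3 |
| beta | 1.25 | 65.5 | 35.3 |
| beta | 1.67 | 76.0 | 24.1 |
| beta | 2.50 | 88.5 | 12.3 |
| epsilon | 0.208 | 13.3 | 86.3 |
| epsilon | 0.333 | 21.9 | 78.2 |
| epsilon | 0.500 | 33.0 | 66.7 |
| epsilon | 0.833 | 54.1 | 44.9 |
| epsilon | 1.67 | 84.3 | 15.7 |
| epsilon | 2.50 | 94.0 | 5.4 |
| eta | 0.208 | 20.3 | 79.5 |
| eta | 0.333 | 30.6 | 69.7 |
| eta | 0.625 | 50.0 | 50.5 |
| eta | 1.25 | 74.5 | 25.5 |
| eta | 2.50 | 93.6 | 7.3 |

(readings scatter by 0.5 percentage points)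

- every charge counts on the volume at the start, and the solution that is fed holds the whole dose
- what was read earlier has a scatter of 0.5 percentage points, one standard deviation
- a reading or a percentage of target counts all its forms, free or not

* target present at 3.0 d, in percent of the substrate charged
* substrate present at 3.0 d, in percent of the substrate charged

Early in beta and epsilon, which hold the flask's substrate charge, s follows the dose line, falling by f = 0.667 d⁻¹ in fractions of the substrate charge. Eta, with 0.70 M of substrate, stands above its own dose line at 0.208 d: 79.5 % against 72.3 %. Late in a run, s decays first order (pseudo-first-order) with a constant k, which I read from the last two readings. I assume k goes with the root of initiator. Scaled to the flask's charge, beta gives 0.984 d⁻¹ and epsilon 1.05 d⁻¹, while eta, with the flask's initiator, reads 1.00 d⁻¹. The two laws meet at the changeover fraction c = f/k, which is 0.656 with the mean constant. Below c,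

s = c · exp(1/c − 1 − f t/c)

Roughly, the flask's s at 3.0 d lies under beta's 12.3 % at 2.50 d and above 4.29 %, which is decay from the start at the faster constant. Tightened, the formula with the two constants gives 4.84 % to 5.70 %, and with the mean c I commit to 5.25 %.

The forecast gives 5.2 % substrate (4 % to 6.7 %) and 94.7 % target (93 % to 96 %), holding that “substrate decays first order and is nearly independent of reagent”. Its substrate value stands inside my bracket.

The flask gives 4.90 % substrate and 95.1 % target, also inside the bracket.

    reagent + target ⇌ idle adduct, settled at all times (K = 0.300 M⁻¹)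
    reagent + chain carrier → target + initiating radical (k = 2.80 × 10⁶ M⁻¹ h⁻¹)
    2 initiating radical → ended chains (k = 1.00 × 10⁸ M⁻¹ s⁻¹)
    substrate + initiating radical ⇌ chain carrier (K = 1300 M⁻¹, k = 3.50 × 10⁶ M⁻¹ h⁻¹)
    initiator → 2 initiating radical (k = 0.00240 h⁻¹)

The neighbour charged with 0.11 M of initiator takes the same reckoning. The root of its charge shrinks the changeover fraction to 0.331, so in the reckoning s stays on the dose line until 1.00 d, against 0.516 d in the flask. The formula then leaves 0.592 % of the substrate at 3.0 d. The neighbour gives 0.556 % substrate, with 99.4 % target.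

Readings and results stem from a simulated flask for an exercise.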